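All runs were computed for substances that don't exist; noise was put on by code.

The reading comes at 3.0 h, so for each new flask I ask how much still happens after the last earlier reading at 120 min.

common to all: electrophile 0.30 M

| flask | nucleophile | free base | remark | time |
|---|---|---|---|---|
| alpha | 0.36 M | 0.62 M | run made earlier |  |
| gamma | 0.36 M | 2 M | run made earlier |  |
| south-east | 0.360 M | 1.80 M |  | 3.0 h |
| west | 0.360 M | 0.450 M |  | 3.0 h |
| east | 0.360 M | 0.900 M |  | 3.0 h |

| run | time / min | electrophile / % | target / % |
|---|---|---|---|
| alpha | 20.0 | 63.9 | 36.7 |
| alpha | 40.0 | 56.0 | 44.3 |
| alpha | 60.0 | 54.2 | 46.6 |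
| alpha | 80.0 | 51.4 | 47.3 |
| alpha | 120 | 51.0 | 49.1 |
| gamma | 10.0 | 73.2 | 26.8 |
| gamma | 15.0 | 68.4 | 32.4 |
| gamma | 30.0 | 58.7 | 41.6 |
| gamma | 50.0 | 53.9 | 45.8 |
| gamma | 80.0 | 51.3 | 47.5 |
| gamma | 120 | 49.3 | 50.3 |

(standard deviation of a reading: 0.5 percentage points)

* part of the electrophile that has reacted at the end, south-east
* part of the electrophile that has reacted at the end, west
* part of the electrophile that has reacted at the end, east
* what raising the concentration of free base from its lowest to its highest value here does to the part of the electrophile that has reacted (changes below 5 percentage points count as none) (it rises / it falls / no change)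



How far has the alpha run slowed? Its first slope over its last slope is 40.8, a rough reading given the scatter. Is that simple consumption? If forming target were the nucleophile's one fate, subtraction would leave c(nucleophile) at 0.213 M at the last alpha reading, with the electrophile down to about half. A rate following their product would fall by a factor of 3.32, far less than the reading. So I suspect that much of the nucleophile no longer reacts, and I define the nucleophile cost, the nucleophile charged per target formed, which at the last alpha reading is 2.44. The gamma run gives 2.39 at its last reading, with 3.23 times the free base.

Does free base matter? The two costs differ by 0.0583, so I read no clear effect of free base across that span, treat the nucleophile as the limiting reagent and expect no change, although the free base of west lies below the alpha charge. The last slope, kept for the remaining time, adds 2.7 percentage points, so I commit to 51.8% in each flask.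

The forecast, from “Both runs flatten near 50% conversion”, gives 52% for south-east, 51% for west, 52% for east and no change, differing from mine in west.

The flasks give 51.8% for south-east, 50.5% for west, 50.9% for east, and no change, with a change of 1.3 points.

    electrophile + nucleophile → acid set free + target (k = 0.00236 M⁻¹ s⁻¹)
    nucleophile + acid set free ⇌ protonated nucleophile, settled at all times (K = 2300 M⁻¹)
    acid set free + free base ⇌ salt of the base (K = 13.0 M⁻¹, k = 0.0895 M⁻¹ s⁻¹)
    free base ⇌ dormant form (K = 14.0, k = 9.57 × 10⁻⁴ s⁻¹)
    2 nucleophile → homo dimer (k = 9.87 × 10⁻⁴ M⁻¹ s⁻¹)

In east, the half-life of electrophile by the target step grows from 0.65 h at 0.185 h, shorter than the time of reading, to 26 h at 3.00 h, longer than it. By then east holds 0.888% of its nucleophile free, beside 0.123 M protonated nucleophile and 0.0403 M homo dimer, and its cost is 2.36. For the same flask with 1.2 M of electrophile, the alpha cost reckons 12.3%, while that flask gives 18.4%, a cost of 1.63.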